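## The problem

1. The target is a 1,2-dioxane (ring O1–O2–C3–C4–C5–C6) with CH2CO2H on C3, a cis ethyl on C4, and on the quaternary C6 an ethyl group plus the chain C7–C14, with 3R,4R,6S,10R centers and 7E,11E alkenes.
2. C6 is the hardest atom: a fully substituted, allylic, peroxide-bearing carbon whose ethyl and alkenyl substituents are close in size, so a ring closure onto a planar C6 (cation, radical or Michael acceptor) has no reason to choose a face and can also leak oxygen to C8.
3. The C7=C8 bond is the second trap: C8 carries ethyl and CH2R, which are nearly isosteric, so no olefination, enolisation or elimination can tell E from Z; only a transition state that distinguishes H from C6 on C7 can.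
4. C10 lies 1,5 to C6 across this alkene and is out of reach of ring control.
5. The acetic acid arm on C3 is axial on the chair that keeps both ethyl groups equatorial, so it must be installed kinetically; an equilibrating conjugate addition would favour the trans isomer.
6. The O–O bond rules out phosphines, low-valent metals, hydrogenation and strong hydrides; the C3–H of a β-peroxy carbonyl is base-labile (Kornblum–DeLaMare cleavage, retro-oxa-Michael); the tertiary allylic C6–O bond is acid-labile.
7. The feature that opens the problem is the unit C7=C8(Et)–C9H2–C10H(Et)–C11: it is the γ,δ-unsaturated acid retron of a [3,3] shift once C11 is read as a carboxyl carbon. Its precursor carries an ester oxygen on C7, next to C6 with the ring oxygen O1, and this vicinal O/OO pair is exactly what a C6–C7 epoxide leaves when H2O2 opens it at the tertiary carbon.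

## Retrosynthesis

**C2–C3 bond.** Acid 33 comes from methyl ester 32. Ester 32 is cut between C2 and C3 into the cyclic peroxycarbenium ion 31 (from methyl peroxyacetal 29) and silyl ketene acetal 30. The neighbouring cut, O2–C3 by oxa-Michael addition, would leave C3 to a reversible reaction that prefers the trans isomer. The chosen cut lets the ring exist first and lets C3 be set by axial attack on a conformationally locked cation. It also means that every earlier intermediate can be a mixture at C3. The forward step must ionise at C3 and not at the allylic C6.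

**C11=C12 bond.** Peroxyacetal 29 is cut at the disubstituted alkene into aldehyde 24 and sulfone 28 (from thiol 25 and bromide 26 via sulfide 27). This is preferred to a cross-coupling at C8–C9 because it uses no metal. Aldehyde 24 is the reduced form of acid 21, reached through alcohol 23.

**C9–C10 bond (key).** Acid 21 is the Ireland–Claisen product of butanoate 18: C9–C10 is cut and the oxygen is returned to C7. This one step answers problems 3 and 4 from a stereocenter on C7 that the route owns anyway. The eight-carbon side chain with its alkene and its stereocenter shrinks to a 2-methylidenebutyl carbinol (alcohol 16) and butanoic anhydride 17. The forward reaction needs a chair transition state, a defined ketene acetal geometry, and survival of the peroxide under one equivalent of amide base.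

**O1–C6 and O2–C3 bonds.** Peroxyacetal 16 comes from peroxyhemiacetal 15, which is cut at both C–O bonds of the peroxide into epoxy aldehyde 13 and H2O2. This is preferred to closing onto a planar C6 because the C6–O bond forms by inversion of a configurationally defined epoxide carbon. The hydroxyl left on C7 is not waste but the handle for the [3,3] step. The precursor is acyclic and its only oxygen stereochemistry comes from one epoxidation.

**Epoxide.** Aldehyde 13 comes from Weinreb amide 12, and 12 from diene 11 by catalytic asymmetric epoxidation of the trisubstituted alkene. One reaction sets C6 and C7. The 1,1-disubstituted alkene is the less nucleophilic one and stays.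

**C6–ethyl and C7–C8 bonds.** Diene 11 is cut into alkyne 6, ethylmagnesium bromide 7 and 2-bromobut-1-ene 8 (via alkenylcopper 9 and alkenylzinc 10). Ethyl and CH2R on C6 are again too alike for an olefination, so the geometry is taken from a syn addition to an alkyne.

**C4–C5 bond.** Amide 6 comes from imide 5, made by alkylating acyl oxazolidinone 3 (from 1 and 2) with propargyl bromide 4. C4 is the only center bought from an auxiliary.

## Roads not taken

**Alternative 1:** (the obvious route) cut O2–C3 by oxa-Michael addition and O1–C6 by making a tertiary allylic hydroperoxide. Acid-mediated H2O2 substitution or radical hydroperoxidation would give hydroperoxy trienoate A1, and base would close it to the ring. The chosen plan is better for three reasons: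
- C6 would arise from a planar allyl cation or radical, giving both epimers and the C8-transposed peroxide.
- The 3,4-relationship would be left to a reversible addition.
- The triene precursor still needs the C7=C8 geometry and C10 to be made separately.

**Alternative 2:** cut C8–C9 after the ring is built, joining vinyl iodide A2 and alkylzinc A3 by sp2–sp3 coupling under zerovalent palladium. This needs an organozinc and a low-valent metal beside the O–O bond. It also needs a separate asymmetric synthesis of the C10 fragment and several steps to put a geometrically defined iodoalkene on a neopentyl-type carbon, and it does nothing for C6. The chosen plan takes geometry and C10 from the C7 carbinol at no extra cost.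

**Alternative 3:** (biomimetic) Schenck ene reaction of singlet oxygen with the C6=C7 alkene of trienoate A4 would give A1 with the alkene shifted to C7=C8, followed by oxa-Michael closure in the same flask. The ene step must abstract the methine hydrogen on C8, whose reactive perpendicular conformation suffers A(1,3) strain. The hydrogens on C5 and on the C6 ethyl group would react instead and put oxygen on C7. The two reactive C8 rotamers would give E and Z alkenes with opposite C6 configuration, and C3 is again uncontrolled.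

Key step: step 10

## Route

Assumption: atom labels C1–C14, O1 and O2 follow the target in all compounds. Compounds 15–29 are carried as mixtures of both C3 epimers, because step 16 makes them converge.

Step 1
Reactants: 1 (4S)-4-benzyl-1,3-oxazolidin-2-one; 2 butanoyl chloride
Product: 3 (4S)-4-benzyl-3-butanoyl-1,3-oxazolidin-2-one
Conditions: n-BuLi, THF, −78 °C; then 2, −78 → 0 °C
Reagents that add atoms: none
Why: N-acylation of the lithiated oxazolidinone loads the auxiliary; no stereocenter is formed.

Step 2
Reactants: 3 (4S)-4-benzyl-3-butanoyl-1,3-oxazolidin-2-one; 4 3-bromoprop-1-yne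
Product: 5 (4S)-4-benzyl-3-[(2R)-2-ethylpent-4-ynoyl]-1,3-oxazolidin-2-one
Conditions: NaN(SiMe3)2, THF, −78 °C; then 4, −78 → −40 °C
Reagents that add atoms: none
Why: Evans asymmetric alkylation; the chelated Z sodium enolate is alkylated on the face opposite the benzyl group, which should set C4 as R.

Step 3
Reactants: 5 (4S)-4-benzyl-3-[(2R)-2-ethylpent-4-ynoyl]-1,3-oxazolidin-2-one
Product: 6 (2R)-2-ethyl-N-methoxy-N-methylpent-4-ynamide
Conditions: MeNHOMe·HCl, AlMe3, CH2Cl2, 0 °C → rt
Reagents that add atoms: N,O-dimethylhydroxylamine hydrochloride, CNOC.Cl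
Why: Aluminium amide transamidation to the Weinreb amide releases the auxiliary without touching C4 and gives a carbonyl group that should be inert to organocopper reagents and to Oxone and that stops at the aldehyde on hydride reduction.

Step 4
Reactants: 6 (2R)-2-ethyl-N-methoxy-N-methylpent-4-ynamide; 7 ethylmagnesium bromide; 8 2-bromobut-1-ene
Product: 11 (2R,4E)-2,4,6-triethyl-N-methoxy-N-methylhepta-4,6-dienamide, via alkenylcopper 9 (not isolated), via alkenylzinc bromide 10 (not isolated)
Conditions: 7, CuBr·SMe2, Et2O/Me2S, −45 °C; 6, −25 °C; then ZnBr2, Pd(PPh3)4 (5 mol %), 8, THF, −20 °C → rt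
Reagents that add atoms: none
Why: Normant syn-carbocupration puts ethyl on C6 and copper on C7 on the same side of the alkyne; transmetalation to zinc and Negishi-type coupling with 8 replace the metal with retention, so ethyl ends cis to C8 and the E diene should result.

Step 5
Reactants: 11 (2R,4E)-2,4,6-triethyl-N-methoxy-N-methylhepta-4,6-dienamide
Product: 12 (2R)-3-[(2R,3R)-3-(but-1-en-2-yl)-2-ethyloxiran-2-yl]-2-ethyl-N-methoxy-N-methylpropanamide
Conditions: D-fructose-derived Shi ketone (1,2:4,5-di-O-isopropylidene-β-D-erythro-hexo-2,3-diulo-2,6-pyranose, 30 mol %), Oxone (2KHSO5·KHSO4·K2SO4), K2CO3, Bu4NHSO4, MeCN/CH2(OMe)2/aq. borate buffer pH 10.5, 0 °C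
Reagents that add atoms: Oxone (active component potassium peroxymonosulfate), [K+].[O-]S(=O)(=O)OO
Why: Shi asymmetric epoxidation by a chiral dioxirane; the trisubstituted C6=C7 bond is more nucleophilic than the 1,1-disubstituted one, and the spiro transition-state model that gives R,R epoxides from trans and trisubstituted alkenes predicts the 6R,7R epoxide.

Step 6
Reactants: 12 (2R)-3-[(2R,3R)-3-(but-1-en-2-yl)-2-ethyloxiran-2-yl]-2-ethyl-N-methoxy-N-methylpropanamide
Product: 13 (2R)-3-[(2R,3R)-3-(but-1-en-2-yl)-2-ethyloxiran-2-yl]-2-ethylpropanal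
Conditions: iBu2AlH, THF, −78 °C; aq. potassium sodium tartrate
Reagents that add atoms: none
Why: Weinreb amide reduction stops at the chelated hemiaminal, which gives the aldehyde on work-up; the epoxide should not react with iBu2AlH at −78 °C.

Step 7
Reactants: 13 (2R)-3-[(2R,3R)-3-(but-1-en-2-yl)-2-ethyloxiran-2-yl]-2-ethylpropanal
Product: 15 (3RS,4R,6S)-4,6-diethyl-6-[(1R)-1-hydroxy-2-methylidenebutyl]-1,2-dioxan-3-ol, via hydroperoxy aldehyde 14 (not isolated)
Conditions: anhydrous ethereal H2O2 (excess), H3PMo12O40 (5 mol %), Et2O, 0 °C → rt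
Reagents that add atoms: hydrogen peroxide, OO
Why: Molybdenum-catalysed perhydrolysis of a trisubstituted epoxide opens the oxirane at its more substituted carbon with inversion, so C6 becomes S and C7 keeps its R hydroxyl; the tertiary hydroperoxide then adds to the aldehyde to close the six-membered peroxyhemiacetal. Attack at C6 rather than at allylic C7 is expected because a tertiary carbon carries positive charge better than a secondary allyl terminus without a donor at its far end.

Step 8
Reactants: 15 (3RS,4R,6S)-4,6-diethyl-6-[(1R)-1-hydroxy-2-methylidenebutyl]-1,2-dioxan-3-ol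
Product: 16 (1R)-1-[(3S,5R,6RS)-3,5-diethyl-6-methoxy-1,2-dioxan-3-yl]-2-methylidenebutan-1-ol
Conditions: MeOH, pyridinium p-toluenesulfonate (cat.), rt
Reagents that add atoms: methanol, CO
Why: Acid-catalysed acetal exchange takes place only at the peroxyhemiacetal carbon C3 and turns it into a methyl peroxyacetal that no longer ring-opens under base; the C3 configuration is irrelevant.

Step 9
Reactants: 16 (1R)-1-[(3S,5R,6RS)-3,5-diethyl-6-methoxy-1,2-dioxan-3-yl]-2-methylidenebutan-1-ol; 17 butanoic anhydride
Product: 18 (1R)-1-[(3S,5R,6RS)-3,5-diethyl-6-methoxy-1,2-dioxan-3-yl]-2-methylidenebutyl butanoate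
Conditions: 17, 4-(dimethylamino)pyridine, pyridine, CH2Cl2, rt
Reagents that add atoms: none
Why: Nucleophile-catalysed acylation of the hindered C7 alcohol; no stereocenter changes.

Step 10
Reactants: 18 (1R)-1-[(3S,5R,6RS)-3,5-diethyl-6-methoxy-1,2-dioxan-3-yl]-2-methylidenebutyl butanoate
Product: 21 (2R,4E)-5-[(3S,5R,6RS)-3,5-diethyl-6-methoxy-1,2-dioxan-3-yl]-2,4-diethylpent-4-enoic acid, via silyl ketene acetal 19 (not isolated), via trimethylsilyl ester 20 (not isolated)
Conditions: LiN(iPr)2, THF, −78 °C; Me3SiCl/Et3N, −78 °C → rt, then 50 °C; aq. citric acid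
Reagents that add atoms: none
Why: Ireland–Claisen rearrangement: kinetic deprotonation in THF gives the ester enolate with its ethyl group trans to OLi, which is trapped as the E silyl ketene acetal 19 and undergoes a concerted suprafacial [3,3] shift that breaks C7–O and makes C9–C10. The closest known reaction type is the ester enolate Claisen rearrangement of secondary 2-alkylallyl esters with 1,3-chirality transfer. No ring is closed; the only ring involved is the six-membered chair transition state. The new center C10 is controlled by the C7 carbinol center: the dioxanyl group on C7 sits equatorial, which fixes the face of the allyl unit, and the ketene acetal geometry fixes the face of C10, so 7R with the ethyl group cis to the allylic oxygen should give 10R. The same equatorial preference makes the new C7=C8 bond E, with C6 trans to C9, the geometry that no olefination could choose because the two C8 substituents are alike. The step needs chair over boat and clean enolate geometry; the first is helped by the quaternary C6 on the carbinol carbon, the second by deprotonation without a polar additive. The dialkyl peroxide and the peroxyacetal have no acidic carbonyl nearby and should tolerate one equivalent of amide base at −78 °C and the mild heating.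

Step 11
Reactants: 21 (2R,4E)-5-[(3S,5R,6RS)-3,5-diethyl-6-methoxy-1,2-dioxan-3-yl]-2,4-diethylpent-4-enoic acid
Product: 23 (2R,4E)-5-[(3S,5R,6RS)-3,5-diethyl-6-methoxy-1,2-dioxan-3-yl]-2,4-diethylpent-4-en-1-ol, via mixed anhydride 22 (not isolated)
Conditions: iBuOCOCl, N-methylmorpholine, THF, −15 °C; then NaBH4, H2O, 0 °C
Reagents that add atoms: none
Why: Mixed-anhydride activation followed by borohydride reduction; NaBH4 does not reduce dialkyl peroxides, and C10 is not enolised.

Step 12
Reactants: 23 (2R,4E)-5-[(3S,5R,6RS)-3,5-diethyl-6-methoxy-1,2-dioxan-3-yl]-2,4-diethylpent-4-en-1-ol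
Product: 24 (2R,4E)-5-[(3S,5R,6RS)-3,5-diethyl-6-methoxy-1,2-dioxan-3-yl]-2,4-diethylpent-4-enal
Conditions: Dess–Martin periodinane, NaHCO3, CH2Cl2, 0 °C → rt
Reagents that add atoms: none
Why: Buffered Dess–Martin oxidation should give the α-branched aldehyde without epimerisation at C10 and without touching the peroxide.

Step 13
Reactants: 25 1-phenyl-1H-tetrazole-5-thiol; 26 1-bromopropane
Product: 27 1-phenyl-5-(propylsulfanyl)-1H-tetrazole
Conditions: K2CO3, acetone, rt
Reagents that add atoms: none
Why: SN2 alkylation of the thiolate on sulfur.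

Step 14
Reactants: 27 1-phenyl-5-(propylsulfanyl)-1H-tetrazole
Product: 28 1-phenyl-5-(propane-1-sulfonyl)-1H-tetrazole
Conditions: 30 % aq. H2O2, (NH4)6Mo7O24·4H2O (cat.), EtOH, 0 °C → rt
Reagents that add atoms: hydrogen peroxide, OO
Why: Molybdate-catalysed oxidation of the sulfide to the sulfone, the standard preparation of Julia–Kocienski reagents.

Step 15
Reactants: 24 (2R,4E)-5-[(3S,5R,6RS)-3,5-diethyl-6-methoxy-1,2-dioxan-3-yl]-2,4-diethylpent-4-enal; 28 1-phenyl-5-(propane-1-sulfonyl)-1H-tetrazole
Product: 29 (3RS,4R,6S)-4,6-diethyl-6-[(1E,4R,5E)-2,4-diethylocta-1,5-dien-1-yl]-3-methoxy-1,2-dioxane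
Conditions: 28, KN(SiMe3)2, 1,2-dimethoxyethane, −60 °C; then 24, −60 °C → rt
Reagents that add atoms: none
Why: Julia–Kocienski olefination; phenyltetrazolyl sulfones with a potassium counter-ion in an ether solvent give E alkenes, and metalating the sulfone before the aldehyde is added keeps free base away from C10–H and from the peroxide.

Step 16
Reactants: 29 (3RS,4R,6S)-4,6-diethyl-6-[(1E,4R,5E)-2,4-diethylocta-1,5-dien-1-yl]-3-methoxy-1,2-dioxane; 30 tert-butyl[(1-methoxyethenyl)oxy]dimethylsilane
Product: 32 methyl 2-[(3R,4R,6S)-4,6-diethyl-6-[(1E,4R,5E)-2,4-diethylocta-1,5-dien-1-yl]-1,2-dioxan-3-yl]acetate, via peroxycarbenium triflate 31 (not isolated)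
Conditions: Me3SiOTf, 2,6-di-tert-butyl-4-methylpyridine, CH2Cl2, −78 °C
Reagents that add atoms: none
Why: Lewis acid-mediated substitution of a cyclic peroxyacetal through its peroxycarbenium ion with a silyl ketene acetal (Mukaiyama-type addition). Both C3 epimers give the same cation 31; in its half-chair the ethyl groups on C4 and C6 are pseudo-equatorial, and axial attack on the face that leads directly to a chair, anti to the axial C4–H, should place the acetate arm axial and cis to the C4 ethyl group (3R). The acetal oxygen is the most basic site, so ionisation at C3 should outrun ionisation of the allylic C6–O bond.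

Step 17
Reactants: 32 methyl 2-[(3R,4R,6S)-4,6-diethyl-6-[(1E,4R,5E)-2,4-diethylocta-1,5-dien-1-yl]-1,2-dioxan-3-yl]acetate
Product: 33 2-[(3R,4R,6S)-4,6-diethyl-6-[(1E,4R,5E)-2,4-diethylocta-1,5-dien-1-yl]-1,2-dioxan-3-yl]acetic acid
Conditions: LiOH, THF/H2O, 0 °C; then 1 M HCl to pH 3
Reagents that add atoms: lithium hydroxide (one carboxyl oxygen), [Li+].[OH-]
Why: Saponification at low temperature; methyl esters of this class of β-peroxy acids are known to be hydrolysed by LiOH faster than they undergo retro-oxa-Michael opening.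

## Compound list

1 | (4S)-4-benzyl-1,3-oxazolidin-2-one | O=C1N[C@@H](Cc2ccccc2)CO1 | starting material
2 | butanoyl chloride | CCCC(Cl)=O | starting material
3 | (4S)-4-benzyl-3-butanoyl-1,3-oxazolidin-2-one | CCCC(=O)N1[C@@H](Cc2ccccc2)COC1=O | intermediate
4 | 3-bromoprop-1-yne | C#CCBr | starting material
5 | (4S)-4-benzyl-3-[(2R)-2-ethylpent-4-ynoyl]-1,3-oxazolidin-2-one | C#CC[C@@H](CC)C(=O)N1[C@@H](Cc2ccccc2)COC1=O | intermediate
6 | (2R)-2-ethyl-N-methoxy-N-methylpent-4-ynamide | C#CC[C@@H](CC)C(=O)N(C)OC | intermediate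
7 | ethylmagnesium bromide | CC[Mg]Br | starting material
8 | 2-bromobut-1-ene | C=C(Br)CC | starting material
9 | {(1E,4R)-2-ethyl-4-[methoxy(methyl)carbamoyl]hex-1-en-1-yl}copper (MgBr2 complex) | CC/C(=C\[Cu])C[C@@H](CC)C(=O)N(C)OC | intermediate
10 | {(1E,4R)-2-ethyl-4-[methoxy(methyl)carbamoyl]hex-1-en-1-yl}zinc bromide | CC/C(=C\[Zn]Br)C[C@@H](CC)C(=O)N(C)OC | intermediate
11 | (2R,4E)-2,4,6-triethyl-N-methoxy-N-methylhepta-4,6-dienamide | C=C(CC)/C=C(CC)/C[C@@H](CC)C(=O)N(C)OC | intermediate
12 | (2R)-3-[(2R,3R)-3-(but-1-en-2-yl)-2-ethyloxiran-2-yl]-2-ethyl-N-methoxy-N-methylpropanamide | C=C(CC)[C@H]1O[C@]1(CC)C[C@@H](CC)C(=O)N(C)OC | intermediate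
13 | (2R)-3-[(2R,3R)-3-(but-1-en-2-yl)-2-ethyloxiran-2-yl]-2-ethylpropanal | C=C(CC)[C@H]1O[C@]1(CC)C[C@@H](CC)C=O | intermediate
14 | (2R,4S,5R)-2,4-diethyl-4-hydroperoxy-5-hydroxy-6-methylideneoctanal | C=C(CC)[C@@H](O)[C@@](CC)(OO)C[C@@H](CC)C=O | intermediate
15 | (3RS,4R,6S)-4,6-diethyl-6-[(1R)-1-hydroxy-2-methylidenebutyl]-1,2-dioxan-3-ol | C=C(CC)[C@@H](O)[C@]1(CC)C[C@@H](CC)C(O)OO1 | intermediate
16 | (1R)-1-[(3S,5R,6RS)-3,5-diethyl-6-methoxy-1,2-dioxan-3-yl]-2-methylidenebutan-1-ol | C=C(CC)[C@@H](O)[C@]1(CC)C[C@@H](CC)C(OC)OO1 | intermediate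
17 | butanoic anhydride | CCCC(=O)OC(=O)CCC | starting material
18 | (1R)-1-[(3S,5R,6RS)-3,5-diethyl-6-methoxy-1,2-dioxan-3-yl]-2-methylidenebutyl butanoate | C=C(CC)[C@@H](OC(=O)CCC)[C@]1(CC)C[C@@H](CC)C(OC)OO1 | intermediate
19 | {[(1E)-1-{(1R)-1-[(3S,5R,6RS)-3,5-diethyl-6-methoxy-1,2-dioxan-3-yl]-2-methylidenebutoxy}but-1-en-1-yl]oxy}trimethylsilane | C=C(CC)[C@@H](O/C(O[Si](C)(C)C)=C\CC)[C@]1(CC)C[C@@H](CC)C(OC)OO1 | intermediate
20 | trimethylsilyl (2R,4E)-5-[(3S,5R,6RS)-3,5-diethyl-6-methoxy-1,2-dioxan-3-yl]-2,4-diethylpent-4-enoate | C[Si](C)(C)OC(=O)[C@H](CC)C/C(CC)=C/[C@]1(CC)C[C@@H](CC)C(OC)OO1 | intermediate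
21 | (2R,4E)-5-[(3S,5R,6RS)-3,5-diethyl-6-methoxy-1,2-dioxan-3-yl]-2,4-diethylpent-4-enoic acid | OC(=O)[C@H](CC)C/C(CC)=C/[C@]1(CC)C[C@@H](CC)C(OC)OO1 | intermediate
22 | (2R,4E)-5-[(3S,5R,6RS)-3,5-diethyl-6-methoxy-1,2-dioxan-3-yl]-2,4-diethylpent-4-enoic 2-methylpropyl carbonic anhydride | CC(C)COC(=O)OC(=O)[C@H](CC)C/C(CC)=C/[C@]1(CC)C[C@@H](CC)C(OC)OO1 | intermediate
23 | (2R,4E)-5-[(3S,5R,6RS)-3,5-diethyl-6-methoxy-1,2-dioxan-3-yl]-2,4-diethylpent-4-en-1-ol | OC[C@H](CC)C/C(CC)=C/[C@]1(CC)C[C@@H](CC)C(OC)OO1 | intermediate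
24 | (2R,4E)-5-[(3S,5R,6RS)-3,5-diethyl-6-methoxy-1,2-dioxan-3-yl]-2,4-diethylpent-4-enal | O=C[C@H](CC)C/C(CC)=C/[C@]1(CC)C[C@@H](CC)C(OC)OO1 | intermediate
25 | 1-phenyl-1H-tetrazole-5-thiol | SC1=NN=NN1c1ccccc1 | starting material
26 | 1-bromopropane | CCCBr | starting material
27 | 1-phenyl-5-(propylsulfanyl)-1H-tetrazole | CCCSC1=NN=NN1c1ccccc1 | intermediate
28 | 1-phenyl-5-(propane-1-sulfonyl)-1H-tetrazole | CCCS(=O)(=O)C1=NN=NN1c1ccccc1 | intermediate
29 | (3RS,4R,6S)-4,6-diethyl-6-[(1E,4R,5E)-2,4-diethylocta-1,5-dien-1-yl]-3-methoxy-1,2-dioxane | CC/C=C/[C@H](CC)C/C(CC)=C/[C@]1(CC)C[C@@H](CC)C(OC)OO1 | intermediate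
30 | tert-butyl[(1-methoxyethenyl)oxy]dimethylsilane | C=C(OC)O[Si](C)(C)C(C)(C)C | starting material
31 | (4R,6S)-4,6-diethyl-6-[(1E,4R,5E)-2,4-diethylocta-1,5-dien-1-yl]-5,6-dihydro-4H-1,2-dioxin-2-ium trifluoromethanesulfonate | CC/C=C/[C@H](CC)C/C(CC)=C/[C@]1(CC)C[C@@H](CC)C=[O+]O1.[O-]S(=O)(=O)C(F)(F)F | intermediate
32 | methyl 2-[(3R,4R,6S)-4,6-diethyl-6-[(1E,4R,5E)-2,4-diethylocta-1,5-dien-1-yl]-1,2-dioxan-3-yl]acetate | CC/C=C/[C@H](CC)C/C(CC)=C/[C@]1(CC)C[C@@H](CC)[C@@H](CC(=O)OC)OO1 | intermediate
33 | 2-[(3R,4R,6S)-4,6-diethyl-6-[(1E,4R,5E)-2,4-diethylocta-1,5-dien-1-yl]-1,2-dioxan-3-yl]acetic acid | CC/C=C/[C@H](CC)C/C(=C/[C@]1(CC)C[C@@H](CC)[C@@H](CC(=O)O)OO1)CC | target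

## Step count and least certain steps

Total: 17 steps. Longest linear sequence: 15 steps (steps 1–12 and 15–17); steps 13–14 make the sulfone on a side branch.

**Step 10 (key step).** The most likely failure is erosion of stereocontrol at C10. The ketene acetal geometry required by the 7R center puts the C10 ethyl group pseudo-axial, where it meets the ethyl group on C8, so part of the material may pass through a boat transition state; incomplete enolate geometry would add to this. Base-induced cleavage of the peroxide is a lesser risk.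
Fallback: let the [3,3] shift set only the alkene geometry and let an auxiliary set C10. Starting from alcohol 16, acetylation would give the acetate F1. Its Ireland–Claisen rearrangement (no enolate geometry to control) would give the acid F2. Acylation of (4R)-4-benzyl-1,3-oxazolidin-2-one through the pivaloyl mixed anhydride would give the imide F3. Alkylation of its sodium enolate with ethyl triflate would give the ethylated imide F4. Reductive removal of the auxiliary with LiBH4 returns to the route at alcohol 23.

**Step 7.** The most likely failure is opening of the epoxide by the wrong nucleophile: five-membered ring participation by the aldehyde or perhydrate oxygen in competition with H2O2, or attack at the allylic carbon C7.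
Fallback: remove the carbonyl group before the perhydrolysis. Starting from aldehyde 13, NaBH4 reduction would give the epoxy alcohol F5, which is silylated at once with tert-butyldiphenylsilyl chloride to the silyl ether F6. Perhydrolysis with H2O2 and H3PMo12O40 would give the hydroperoxide silyl ether F7. Bu4NF would give the hydroperoxy diol F8. Selective oxidation of the primary alcohol with TEMPO and PhI(OAc)2 would give hydroperoxy aldehyde 14, which closes to 15, where the route is rejoined.

**Step 16.** The most likely failure is ionisation of the tertiary allylic C6–O bond by the Lewis acid, followed by loss of the ring, or loss of a proton from C4 of the cation.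
Fallback: classical oxa-Michael ring closure. Starting from 29, mild aqueous acid would hydrolyse the acetal to the peroxyhemiacetal F9. A Horner–Wadsworth–Emmons reaction of its open form with trimethyl phosphonoacetate under Masamune–Roush conditions would give the hydroperoxy enoate F10. Amine-promoted 6-exo conjugate addition (Et2NH, CF3CH2OH) would give ester 32 together with its C3 epimer, to be separated; the route is rejoined at 32.

**Step 15.** The most likely failure is partial loss of E selectivity and epimerisation of the α-branched aldehyde at C10 under the basic conditions.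
Fallback: Wittig methylenation of aldehyde 24 (Ph3P=CH2) would give the terminal alkene F11. Cross-metathesis with excess (E)-hex-3-ene under the second-generation Grubbs catalyst RuCl2(=CHPh)(PCy3)(H2IMes) should favour the E disubstituted alkene and leave the hindered trisubstituted alkene alone, returning to the route at 29.

## Further compounds

F1 | step 10 | (1R)-1-[(3S,5R,6RS)-3,5-diethyl-6-methoxy-1,2-dioxan-3-yl]-2-methylidenebutyl acetate | C=C(CC)[C@@H](OC(C)=O)[C@]1(CC)C[C@@H](CC)C(OC)OO1
F2 | step 10 | (4E)-5-[(3S,5R,6RS)-3,5-diethyl-6-methoxy-1,2-dioxan-3-yl]-4-ethylpent-4-enoic acid | OC(=O)CC/C(CC)=C/[C@]1(CC)C[C@@H](CC)C(OC)OO1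
F3 | step 10 | (4R)-4-benzyl-3-{(4E)-5-[(3S,5R,6RS)-3,5-diethyl-6-methoxy-1,2-dioxan-3-yl]-4-ethylpent-4-enoyl}-1,3-oxazolidin-2-one | O=C(CC/C(CC)=C/[C@]1(CC)C[C@@H](CC)C(OC)OO1)N1[C@H](Cc2ccccc2)COC1=O
F4 | step 10 | (4R)-4-benzyl-3-{(2R,4E)-5-[(3S,5R,6RS)-3,5-diethyl-6-methoxy-1,2-dioxan-3-yl]-2,4-diethylpent-4-enoyl}-1,3-oxazolidin-2-one | O=C([C@H](CC)C/C(CC)=C/[C@]1(CC)C[C@@H](CC)C(OC)OO1)N1[C@H](Cc2ccccc2)COC1=O
F5 | step 7 | (2R)-3-[(2R,3R)-3-(but-1-en-2-yl)-2-ethyloxiran-2-yl]-2-ethylpropan-1-ol | C=C(CC)[C@H]1O[C@]1(CC)C[C@@H](CC)CO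
F6 | step 7 | {(2R)-3-[(2R,3R)-3-(but-1-en-2-yl)-2-ethyloxiran-2-yl]-2-ethylpropoxy}(tert-butyl)diphenylsilane | C=C(CC)[C@H]1O[C@]1(CC)C[C@@H](CC)CO[Si](c1ccccc1)(c1ccccc1)C(C)(C)C
F7 | step 7 | (4R,5S,7R)-8-[(tert-butyldiphenylsilyl)oxy]-5,7-diethyl-5-hydroperoxy-3-methylideneoctan-4-ol | C=C(CC)[C@@H](O)[C@@](CC)(OO)C[C@@H](CC)CO[Si](c1ccccc1)(c1ccccc1)C(C)(C)C
F8 | step 7 | (2R,4S,5R)-2,4-diethyl-4-hydroperoxy-6-methylideneoctane-1,5-diol | C=C(CC)[C@@H](O)[C@@](CC)(OO)C[C@@H](CC)CO
F9 | step 16 | (3RS,4R,6S)-4,6-diethyl-6-[(1E,4R,5E)-2,4-diethylocta-1,5-dien-1-yl]-1,2-dioxan-3-ol | CC/C=C/[C@H](CC)C/C(CC)=C/[C@]1(CC)C[C@@H](CC)C(O)OO1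
F10 | step 16 | methyl (2E,4R,6S,7E,10R,11E)-4,6,8,10-tetraethyl-6-hydroperoxytetradeca-2,7,11-trienoate | CC/C=C/[C@H](CC)C/C(CC)=C/[C@@](CC)(OO)C[C@@H](CC)/C=C/C(=O)OC
F11 | step 15 | (3RS,4R,6S)-4,6-diethyl-6-[(1E,4R)-2,4-diethylhexa-1,5-dien-1-yl]-3-methoxy-1,2-dioxane | C=C[C@H](CC)C/C(CC)=C/[C@]1(CC)C[C@@H](CC)C(OC)OO1
A1 | alternative 1 | methyl (2E,4R,6RS,7E,10R,11E)-4,6,8,10-tetraethyl-6-hydroperoxytetradeca-2,7,11-trienoate | CC/C=C/[C@H](CC)C/C(CC)=C/C(CC)(OO)C[C@@H](CC)/C=C/C(=O)OC
A2 | alternative 2 | methyl 2-[(3R,4R,6S)-4,6-diethyl-6-[(1E)-2-iodobut-1-en-1-yl]-1,2-dioxan-3-yl]acetate | CC/C(I)=C\[C@]1(CC)C[C@@H](CC)[C@@H](CC(=O)OC)OO1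
A3 | alternative 2 | [(2S,3E)-2-ethylhex-3-en-1-yl]zinc iodide | CC/C=C/[C@H](CC)C[Zn]I
A4 | alternative 3 | methyl (2E,4R,6E,8RS,10R,11E)-4,6,8,10-tetraethyltetradeca-2,6,11-trienoate | CC/C=C/[C@H](CC)CC(CC)/C=C(CC)/C[C@@H](CC)/C=C/C(=O)OC
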